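The target is (2Z,3S,3aR,5R,6aS)-3-bromo-5-[(1S)-1-bromopropyl]-2-[(3Z)-hex-3-en-5-yn-1-ylidene]hexahydrofuro[3,2-b]furan. The route has 22 steps, with a longest linear sequence of 17.

## Retrosynthetic overview
1. Ring A (enol ether) is closed last. The C7–O bond comes from 5-exo-dig addition of C10–OH to a C6≡C7 alkyne, which gives the 6Z geometry. C8–Br comes from SN2 inversion of an (8S)-propargylic alcohol.
2. C5–C6 comes from a copper acetylide and (Z)-BrCH2CH=CH–C≡C–SiMe3, made from ethyl propiolate. C7–C8 comes from Me3SiC≡CLi and a Weinreb amide, followed by asymmetric transfer hydrogenation of the ynone.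
3. C13–Br comes from inversion of the (13R)-carbinol. Ring B comes from 5-exo opening of a (12S,13S)-epoxide by C9–OH, and C13 is then corrected by oxidation and Felkin reduction.
4. The key C9–C10 bond comes from the boron syn-aldol of the (R)-4-benzyloxazolidinone benzyloxyacetimide with (E)-hex-3-enal.
5. Ring order: ring B first (step 7), ring A last (step 21).

Assumption: positions are numbered along the chain from C1 (alkyne CH) to C15 (CH3). In this numbering the given SMILES is (3Z,6Z,8S,9R,10S,12R,13S). Ring A is O–C7–C8–C9–C10 and ring B is O–C9–C10–C11–C12. TBS stands for tert-butyldimethylsilyl.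

## Route

Step 1
Reactants: 1 (4R)-4-benzyl-1,3-oxazolidin-2-one; 2 (benzyloxy)acetyl chloride
Product: 4 (4R)-4-benzyl-3-[(benzyloxy)acetyl]-1,3-oxazolidin-2-one, via N-lithio oxazolidinone 3 (not isolated)
Conditions: n-BuLi (1.0 equiv), THF, −78 °C; then 2, −78 → 0 °C
Reagents that add atoms: none
Why: N-acylation of the lithiated Evans auxiliary by an acid chloride is a clean acyl substitution that touches no stereocentre.

Step 2
Reactants: 5 (E)-hex-3-en-1-ol
Product: 6 (E)-hex-3-enal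
Conditions: Dess–Martin periodinane (1.2 equiv), CH2Cl2, 0 °C → rt; cold aq NaHCO3/Na2S2O3 wash; dried CH2Cl2 solution used at once
Reagents that add atoms: none
Why: Dess–Martin oxidation is base-free, so the β,γ-alkene neither moves into conjugation nor loses its E geometry.

Step 3
Reactants: 4 (4R)-4-benzyl-3-[(benzyloxy)acetyl]-1,3-oxazolidin-2-one; 6 (E)-hex-3-enal
Product: 9 (4R)-4-benzyl-3-[(2R,3S,5E)-2-(benzyloxy)-3-hydroxyoct-5-enoyl]-1,3-oxazolidin-2-one, via Z-boron enolate 7 (not isolated), via boron aldolate 8 (not isolated)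
Conditions: n-Bu2BOTf (1.15 equiv), Et3N (1.3 equiv), CH2Cl2, −78 → 0 °C; 6 (1.5 equiv), −78 → 0 °C; pH 7 buffer, MeOH, 30% H2O2, 0 °C
Reagents that add atoms: none
Why: In this Evans boron syn-aldol the Z-enolate reacts through a chair Zimmerman–Traxler transition state on the face away from the benzyl group of the (R)-auxiliary, forming C9–C10 and setting 9R,10S (syn).

Step 4
Reactants: 9 (4R)-4-benzyl-3-[(2R,3S,5E)-2-(benzyloxy)-3-hydroxyoct-5-enoyl]-1,3-oxazolidin-2-one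
Product: 10 (2R,3S,5E)-2-(benzyloxy)-3-hydroxy-N-methoxy-N-methyloct-5-enamide
Conditions: MeNH(OMe)·HCl (3 equiv), AlMe3 (3 equiv), CH2Cl2, 0 °C; then 9, −10 °C → rt; aq HCl work-up
Reagents that add atoms: N,O-dimethylhydroxylamine hydrochloride, CNOC.Cl
Why: Weinreb transamidation with the aluminium amide is directed to the exocyclic carbonyl by the free β-hydroxyl and leaves C9 and C10 untouched.

Step 5
Reactants: 10 (2R,3S,5E)-2-(benzyloxy)-3-hydroxy-N-methoxy-N-methyloct-5-enamide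
Product: 11 (2R,3S,5E)-2-(benzyloxy)-3-[(tert-butyldimethylsilyl)oxy]-N-methoxy-N-methyloct-5-enamide
Conditions: TBSOTf (1.3 equiv), 2,6-lutidine (2 equiv), CH2Cl2, 0 °C
Reagents that add atoms: tert-butyldimethylsilyl triflate, CC(C)(C)[Si](C)(C)OS(=O)(=O)C(F)(F)F
Why: Silyl ether formation masks C10–OH until ring A is closed, so that only O9 can open the epoxide later.

Step 6
Reactants: 11 (2R,3S,5E)-2-(benzyloxy)-3-[(tert-butyldimethylsilyl)oxy]-N-methoxy-N-methyloct-5-enamide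
Product: 12 (2R,3S)-2-(benzyloxy)-3-[(tert-butyldimethylsilyl)oxy]-4-[(2S,3S)-3-ethyloxiran-2-yl]-N-methoxy-N-methylbutanamide
Conditions: 1,2:4,5-di-O-isopropylidene-β-L-erythro-2,3-hexodiulo-2,6-pyranose (L-fructose-derived Shi ketone, 0.3 equiv), KHSO5 (as 2KHSO5·KHSO4·K2SO4), K2CO3, n-Bu4NHSO4, MeCN/(MeO)2CH2, aq Na2B4O7/Na2EDTA buffer, 0 °C
Reagents that add atoms: potassium peroxymonosulfate, [K+].[O-]S(=O)(=O)OO
Why: In this Shi asymmetric epoxidation the chiral dioxirane meets the E-alkene in a spiro transition state; the L-series ketone gives the (12S,13S)-epoxide under reagent control (the D-series ketone gives R,R).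

Step 7
Reactants: 12 (2R,3S)-2-(benzyloxy)-3-[(tert-butyldimethylsilyl)oxy]-4-[(2S,3S)-3-ethyloxiran-2-yl]-N-methoxy-N-methylbutanamide
Product: 14 (2R,3S,5R)-3-[(tert-butyldimethylsilyl)oxy]-5-[(1S)-1-hydroxypropyl]-N-methoxy-N-methyloxolane-2-carboxamide, via hydroxy epoxide 13 (not isolated)
Conditions: H2 (1 atm), 10% Pd/C, EtOAc, rt; filter; camphor-10-sulfonic acid (0.1 equiv), CH2Cl2, 0 °C → rt
Reagents that add atoms: none
Why: Hydrogenolysis frees C9–OH, and acid-catalysed 5-exo-tet epoxide opening then closes ring B with inversion at C12, giving 12R (2,5-trans and 2,3-cis oxolane) and a 13S carbinol.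

Step 8
Reactants: 14 (2R,3S,5R)-3-[(tert-butyldimethylsilyl)oxy]-5-[(1S)-1-hydroxypropyl]-N-methoxy-N-methyloxolane-2-carboxamide
Product: 15 (2R,3S,5R)-3-[(tert-butyldimethylsilyl)oxy]-N-methoxy-N-methyl-5-propanoyloxolane-2-carboxamide
Conditions: Dess–Martin periodinane (1.3 equiv), CH2Cl2, 0 °C → rt
Reagents that add atoms: none
Why: Neutral Dess–Martin oxidation erases the wrong C13 configuration without epimerising the α-alkoxy centre C12.

Step 9
Reactants: 15 (2R,3S,5R)-3-[(tert-butyldimethylsilyl)oxy]-N-methoxy-N-methyl-5-propanoyloxolane-2-carboxamide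
Product: 16 (2R,3S,5R)-3-[(tert-butyldimethylsilyl)oxy]-5-[(1R)-1-hydroxypropyl]-N-methoxy-N-methyloxolane-2-carboxamide
Conditions: LiBH(s-Bu)3 (1.2 equiv), THF, −78 °C; then NaOH, H2O2, 0 °C
Reagents that add atoms: none
Why: In this polar Felkin–Anh reduction the bulky hydride attacks anti to the ring C12–O bond to give the threo (12R,13R) carbinol, and at −78 °C the ketone reacts far faster than the Weinreb amide.

Step 10
Reactants: 16 (2R,3S,5R)-3-[(tert-butyldimethylsilyl)oxy]-5-[(1R)-1-hydroxypropyl]-N-methoxy-N-methyloxolane-2-carboxamide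
Product: 17 (2R,3S,5R)-5-[(1S)-1-bromopropyl]-3-[(tert-butyldimethylsilyl)oxy]-N-methoxy-N-methyloxolane-2-carboxamide
Conditions: CBr4 (3 equiv), P(n-Oct)3 (3 equiv), toluene, 70 °C
Reagents that add atoms: carbon tetrabromide, BrC(Br)(Br)Br
Why: In this Appel-type bromination bromide displaces the alkoxyphosphonium ion by SN2, inverting 13R to the required 13S.

Step 11
Reactants: 17 (2R,3S,5R)-5-[(1S)-1-bromopropyl]-3-[(tert-butyldimethylsilyl)oxy]-N-methoxy-N-methyloxolane-2-carboxamide; 18 ethynyl(trimethyl)silane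
Product: 20 1-[(2R,3S,5R)-5-[(1S)-1-bromopropyl]-3-[(tert-butyldimethylsilyl)oxy]oxolan-2-yl]-3-(trimethylsilyl)prop-2-yn-1-one, via lithium acetylide 19 (not isolated)
Conditions: 18 (2.2 equiv), n-BuLi (2.0 equiv), THF, −78 °C; then 17, −78 → −20 °C; poured into cold 1 M HCl
Reagents that add atoms: none
Why: In this Weinreb ketone synthesis the chelated tetrahedral adduct stops at mono-addition, the hindered β-alkoxy bromide is inert at low temperature, and the acidic quench keeps the freed amine from adding to the ynone.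

Step 12
Reactants: 20 1-[(2R,3S,5R)-5-[(1S)-1-bromopropyl]-3-[(tert-butyldimethylsilyl)oxy]oxolan-2-yl]-3-(trimethylsilyl)prop-2-yn-1-one
Product: 21 (1S)-1-[(2S,3S,5R)-5-[(1S)-1-bromopropyl]-3-[(tert-butyldimethylsilyl)oxy]oxolan-2-yl]-3-(trimethylsilyl)prop-2-yn-1-ol
Conditions: Ru[(R,R)-TsNCH(Ph)CH(Ph)NH](p-cymene) (5 mol %), i-PrOH, rt
Reagents that add atoms: none
Why: In this Noyori asymmetric transfer hydrogenation the alkynyl group takes the aryl-like position at the (R,R)-catalyst, so reagent control gives the (8S)-carbinol with C8–OH anti to C9–O under base-free conditions (the ring C2 descriptor changes to S by priority only).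

Step 13
Reactants: 21 (1S)-1-[(2S,3S,5R)-5-[(1S)-1-bromopropyl]-3-[(tert-butyldimethylsilyl)oxy]oxolan-2-yl]-3-(trimethylsilyl)prop-2-yn-1-ol
Product: 22 (1S)-1-[(2S,3S,5R)-5-[(1S)-1-bromopropyl]-3-[(tert-butyldimethylsilyl)oxy]oxolan-2-yl]prop-2-yn-1-ol
Conditions: K2CO3 (0.2 equiv), MeOH, 0 °C → rt
Reagents that add atoms: none
Why: Methoxide-catalysed protodesilylation cleaves only the C(sp)–Si bond and leaves the TBS ether and the secondary bromide intact.

Step 14
Reactants: 23 ethyl propiolate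
Product: 24 ethyl (Z)-3-iodoacrylate
Conditions: NaI (1.1 equiv), AcOH, 70 °C
Reagents that add atoms: sodium iodide, [Na+].[I-]
Why: Conjugate hydroiodination proceeds by anti addition of iodide and a proton to the ynoate and gives the Z-iodoalkene that becomes the C3=C4 bond.

Step 15
Reactants: 24 ethyl (Z)-3-iodoacrylate
Product: 25 (Z)-3-iodoprop-2-en-1-ol
Conditions: i-Bu2AlH (2.2 equiv), CH2Cl2, −78 → 0 °C
Reagents that add atoms: none
Why: Excess aluminium hydride takes the ester straight to the allylic alcohol, so the isomerisation-prone Z-iodoacrolein never builds up.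

Step 16
Reactants: 25 (Z)-3-iodoprop-2-en-1-ol; 18 ethynyl(trimethyl)silane
Product: 26 (Z)-5-(trimethylsilyl)pent-2-en-4-yn-1-ol
Conditions: PdCl2(PPh3)2 (2 mol %), CuI (5 mol %), i-Pr2NH (3 equiv), THF, rt
Reagents that add atoms: none
Why: Sonogashira coupling of a vinyl iodide retains the alkene geometry and tolerates the free alcohol.

Step 17
Reactants: 26 (Z)-5-(trimethylsilyl)pent-2-en-4-yn-1-ol
Product: 27 [(Z)-5-bromopent-3-en-1-yn-1-yl]trimethylsilane
Conditions: CBr4 (1.2 equiv), PPh3 (1.2 equiv), CH2Cl2, −20 → 0 °C; used fresh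
Reagents that add atoms: carbon tetrabromide, BrC(Br)(Br)Br
Why: The Appel reaction on a primary allylic alcohol is a fast neutral SN2 that keeps the Z-enyne intact.

Step 18
Reactants: 22 (1S)-1-[(2S,3S,5R)-5-[(1S)-1-bromopropyl]-3-[(tert-butyldimethylsilyl)oxy]oxolan-2-yl]prop-2-yn-1-ol; 27 [(Z)-5-bromopent-3-en-1-yn-1-yl]trimethylsilane
Product: 29 (1S,5Z)-1-[(2S,3S,5R)-5-[(1S)-1-bromopropyl]-3-[(tert-butyldimethylsilyl)oxy]oxolan-2-yl]-8-(trimethylsilyl)oct-5-ene-2,7-diyn-1-ol, via copper acetylide 28 (not isolated)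
Conditions: CuI (1.0 equiv), K2CO3 (1.5 equiv), DMF, 0 °C → rt, argon
Reagents that add atoms: none
Why: Copper-mediated alkyne–allyl halide coupling attacks the primary allylic carbon (SN2) to give the linear skipped enyne with Z retained, and the weak base leaves the free carbinol and the C13 bromide alone.

Step 19
Reactants: 29 (1S,5Z)-1-[(2S,3S,5R)-5-[(1S)-1-bromopropyl]-3-[(tert-butyldimethylsilyl)oxy]oxolan-2-yl]-8-(trimethylsilyl)oct-5-ene-2,7-diyn-1-ol
Product: 30 tert-butyl({(2R,3S,5R)-2-[(1R,5Z)-1-bromo-8-(trimethylsilyl)oct-5-ene-2,7-diyn-1-yl]-5-[(1S)-1-bromopropyl]oxolan-3-yl}oxy)dimethylsilane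
Conditions: CBr4 (1.5 equiv), PPh3 (1.5 equiv), CH2Cl2, −30 → 0 °C
Reagents that add atoms: carbon tetrabromide, BrC(Br)(Br)Br
Why: The Appel bromination of the activated propargylic carbinol is a low-temperature SN2 with inversion, which puts Br syn (threo) to C9–O as in the target, and the cold neutral medium suppresses SN2' bromoallene formation and bromide exchange.

Step 20
Reactants: 30 tert-butyl({(2R,3S,5R)-2-[(1R,5Z)-1-bromo-8-(trimethylsilyl)oct-5-ene-2,7-diyn-1-yl]-5-[(1S)-1-bromopropyl]oxolan-3-yl}oxy)dimethylsilane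
Product: 31 (2R,3S,5R)-2-[(1R,5Z)-1-bromo-8-(trimethylsilyl)oct-5-ene-2,7-diyn-1-yl]-5-[(1S)-1-bromopropyl]oxolan-3-ol
Conditions: 48% aq HF, MeCN, 0 °C → rt
Reagents that add atoms: none
Why: Acidic fluoride desilylation removes the O-TBS group without base, so the propargylic bromide, the acidic C5 methylene and the C-silyl alkyne survive.

Step 21
Reactants: 31 (2R,3S,5R)-2-[(1R,5Z)-1-bromo-8-(trimethylsilyl)oct-5-ene-2,7-diyn-1-yl]-5-[(1S)-1-bromopropyl]oxolan-3-ol
Product: 32 (2Z,3S,3aR,5R,6aS)-3-bromo-5-[(1S)-1-bromopropyl]-2-[(3Z)-6-(trimethylsilyl)hex-3-en-5-yn-1-ylidene]hexahydrofuro[3,2-b]furan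
Conditions: Ph3PAuNTf2 (5 mol %, silver-free), 4 Å MS, CH2Cl2, 0 °C; Et3N quench; Et3N-deactivated SiO2
Reagents that add atoms: none
Why: In this gold-catalysed 5-exo-dig hydroalkoxylation, anti oxyauration followed by protodeauration puts H trans and C5 cis to the ring oxygen (6Z), and the cis arrangement of C10–OH and the C9 side chain on ring B allows only the cis-fused bicycle with exo C8–Br.

Step 22
Reactants: 32 (2Z,3S,3aR,5R,6aS)-3-bromo-5-[(1S)-1-bromopropyl]-2-[(3Z)-6-(trimethylsilyl)hex-3-en-5-yn-1-ylidene]hexahydrofuro[3,2-b]furan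
Product: 33 (2Z,3S,3aR,5R,6aS)-3-bromo-5-[(1S)-1-bromopropyl]-2-[(3Z)-hex-3-en-5-yn-1-ylidene]hexahydrofuro[3,2-b]furan
Conditions: K2CO3 (0.2 equiv), MeOH, 0 °C, 20–30 min; pH 7 buffer quench
Reagents that add atoms: none
Why: Protodesilylation of the enynyl silane is fast and the enol ether is base-stable, while the exo C8–Br can only be attacked from the concave face and has no anti-periplanar hydrogen at C9.

## Compound list
1 | (4R)-4-benzyl-1,3-oxazolidin-2-one | O=C1N[C@H](Cc2ccccc2)CO1 | starting material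
2 | (benzyloxy)acetyl chloride | O=C(Cl)COCc1ccccc1 | starting material
3 | N-lithio-(4R)-4-benzyl-1,3-oxazolidin-2-one | [Li]N1C(=O)OC[C@H]1Cc1ccccc1 | intermediate
4 | (4R)-4-benzyl-3-[(benzyloxy)acetyl]-1,3-oxazolidin-2-one | O=C(COCc1ccccc1)N1C(=O)OC[C@H]1Cc1ccccc1 | intermediate
5 | (E)-hex-3-en-1-ol | CC/C=C/CCO | starting material
6 | (E)-hex-3-enal | CC/C=C/CC=O | intermediate
7 | (Z)-dibutylboron enolate of 4 | CCCCB(CCCC)O/C(=C\OCc1ccccc1)N1C(=O)OC[C@H]1Cc1ccccc1 | intermediate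
8 | O-dibutylboron aldolate of 9 | CC/C=C/C[C@H](OB(CCCC)CCCC)[C@@H](OCc1ccccc1)C(=O)N1C(=O)OC[C@H]1Cc1ccccc1 | intermediate
9 | (4R)-4-benzyl-3-[(2R,3S,5E)-2-(benzyloxy)-3-hydroxyoct-5-enoyl]-1,3-oxazolidin-2-one | CC/C=C/C[C@H](O)[C@@H](OCc1ccccc1)C(=O)N1C(=O)OC[C@H]1Cc1ccccc1 | intermediate
10 | (2R,3S,5E)-2-(benzyloxy)-3-hydroxy-N-methoxy-N-methyloct-5-enamide | CC/C=C/C[C@H](O)[C@@H](OCc1ccccc1)C(=O)N(C)OC | intermediate
11 | (2R,3S,5E)-2-(benzyloxy)-3-[(tert-butyldimethylsilyl)oxy]-N-methoxy-N-methyloct-5-enamide | CC/C=C/C[C@H](O[Si](C)(C)C(C)(C)C)[C@@H](OCc1ccccc1)C(=O)N(C)OC | intermediate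
12 | (2R,3S)-2-(benzyloxy)-3-[(tert-butyldimethylsilyl)oxy]-4-[(2S,3S)-3-ethyloxiran-2-yl]-N-methoxy-N-methylbutanamide | CC[C@@H]1O[C@H]1C[C@H](O[Si](C)(C)C(C)(C)C)[C@@H](OCc1ccccc1)C(=O)N(C)OC | intermediate
13 | (2R,3S)-3-[(tert-butyldimethylsilyl)oxy]-4-[(2S,3S)-3-ethyloxiran-2-yl]-2-hydroxy-N-methoxy-N-methylbutanamide | CC[C@@H]1O[C@H]1C[C@H](O[Si](C)(C)C(C)(C)C)[C@@H](O)C(=O)N(C)OC | intermediate
14 | (2R,3S,5R)-3-[(tert-butyldimethylsilyl)oxy]-5-[(1S)-1-hydroxypropyl]-N-methoxy-N-methyloxolane-2-carboxamide | CC[C@H](O)[C@H]1C[C@H](O[Si](C)(C)C(C)(C)C)[C@@H](O1)C(=O)N(C)OC | intermediate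
15 | (2R,3S,5R)-3-[(tert-butyldimethylsilyl)oxy]-N-methoxy-N-methyl-5-propanoyloxolane-2-carboxamide | CCC(=O)[C@H]1C[C@H](O[Si](C)(C)C(C)(C)C)[C@@H](O1)C(=O)N(C)OC | intermediate
16 | (2R,3S,5R)-3-[(tert-butyldimethylsilyl)oxy]-5-[(1R)-1-hydroxypropyl]-N-methoxy-N-methyloxolane-2-carboxamide | CC[C@@H](O)[C@H]1C[C@H](O[Si](C)(C)C(C)(C)C)[C@@H](O1)C(=O)N(C)OC | intermediate
17 | (2R,3S,5R)-5-[(1S)-1-bromopropyl]-3-[(tert-butyldimethylsilyl)oxy]-N-methoxy-N-methyloxolane-2-carboxamide | CC[C@H](Br)[C@H]1C[C@H](O[Si](C)(C)C(C)(C)C)[C@@H](O1)C(=O)N(C)OC | intermediate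
18 | ethynyl(trimethyl)silane | C#C[Si](C)(C)C | starting material
19 | lithium (trimethylsilyl)acetylide | [Li]C#C[Si](C)(C)C | intermediate
20 | 1-[(2R,3S,5R)-5-[(1S)-1-bromopropyl]-3-[(tert-butyldimethylsilyl)oxy]oxolan-2-yl]-3-(trimethylsilyl)prop-2-yn-1-one | CC[C@H](Br)[C@H]1C[C@H](O[Si](C)(C)C(C)(C)C)[C@@H](O1)C(=O)C#C[Si](C)(C)C | intermediate
21 | (1S)-1-[(2S,3S,5R)-5-[(1S)-1-bromopropyl]-3-[(tert-butyldimethylsilyl)oxy]oxolan-2-yl]-3-(trimethylsilyl)prop-2-yn-1-ol | CC[C@H](Br)[C@H]1C[C@H](O[Si](C)(C)C(C)(C)C)[C@@H](O1)[C@@H](O)C#C[Si](C)(C)C | intermediate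
22 | (1S)-1-[(2S,3S,5R)-5-[(1S)-1-bromopropyl]-3-[(tert-butyldimethylsilyl)oxy]oxolan-2-yl]prop-2-yn-1-ol | CC[C@H](Br)[C@H]1C[C@H](O[Si](C)(C)C(C)(C)C)[C@@H](O1)[C@@H](O)C#C | intermediate
23 | ethyl propiolate | C#CC(=O)OCC | starting material
24 | ethyl (Z)-3-iodoacrylate | CCOC(=O)/C=C\I | intermediate
25 | (Z)-3-iodoprop-2-en-1-ol | OC/C=C\I | intermediate
26 | (Z)-5-(trimethylsilyl)pent-2-en-4-yn-1-ol | OC/C=C\C#C[Si](C)(C)C | intermediate
27 | [(Z)-5-bromopent-3-en-1-yn-1-yl]trimethylsilane | BrC/C=C\C#C[Si](C)(C)C | intermediate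
28 | copper acetylide of 22 | CC[C@H](Br)[C@H]1C[C@H](O[Si](C)(C)C(C)(C)C)[C@@H](O1)[C@@H](O)C#C[Cu] | intermediate
29 | (1S,5Z)-1-[(2S,3S,5R)-5-[(1S)-1-bromopropyl]-3-[(tert-butyldimethylsilyl)oxy]oxolan-2-yl]-8-(trimethylsilyl)oct-5-ene-2,7-diyn-1-ol | CC[C@H](Br)[C@H]1C[C@H](O[Si](C)(C)C(C)(C)C)[C@@H](O1)[C@@H](O)C#CC/C=C\C#C[Si](C)(C)C | intermediate
30 | tert-butyl({(2R,3S,5R)-2-[(1R,5Z)-1-bromo-8-(trimethylsilyl)oct-5-ene-2,7-diyn-1-yl]-5-[(1S)-1-bromopropyl]oxolan-3-yl}oxy)dimethylsilane | CC[C@H](Br)[C@H]1C[C@H](O[Si](C)(C)C(C)(C)C)[C@@H](O1)[C@H](Br)C#CC/C=C\C#C[Si](C)(C)C | intermediate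
31 | (2R,3S,5R)-2-[(1R,5Z)-1-bromo-8-(trimethylsilyl)oct-5-ene-2,7-diyn-1-yl]-5-[(1S)-1-bromopropyl]oxolan-3-ol | CC[C@H](Br)[C@H]1C[C@H](O)[C@@H](O1)[C@H](Br)C#CC/C=C\C#C[Si](C)(C)C | intermediate
32 | (2Z,3S,3aR,5R,6aS)-3-bromo-5-[(1S)-1-bromopropyl]-2-[(3Z)-6-(trimethylsilyl)hex-3-en-5-yn-1-ylidene]hexahydrofuro[3,2-b]furan | C[Si](C)(C)C#C/C=C\C/C=C1\O[C@H]2C[C@H]([C@@H](Br)CC)O[C@H]2[C@@H]1Br | intermediate
33 | (2Z,3S,3aR,5R,6aS)-3-bromo-5-[(1S)-1-bromopropyl]-2-[(3Z)-hex-3-en-5-yn-1-ylidene]hexahydrofuro[3,2-b]furan | C#C/C=C\C/C=C1\O[C@H]2C[C@H]([C@@H](Br)CC)O[C@H]2[C@@H]1Br | target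

## Step count
- Total step count: 22.
- Longest linear sequence: 17 (steps 1, 3–13 and 18–22; the branch through step 2 has the same length).

## The three steps most likely to fail

**Step 21 (gold-catalysed closure of ring A).**
- Risks: competing 6-endo attack at C6, loss of the halophilic catalyst to the propargylic bromide, and acid-induced migration of the enol ether.
- Fallback: close the ring before the C8 bromide exists. It sets out from 29.
- Aqueous HF in MeCN removes the TBS group and gives (2R,3S,5R)-5-[(1S)-1-bromopropyl]-2-[(1S,5Z)-1-hydroxy-8-(trimethylsilyl)oct-5-ene-2,7-diyn-1-yl]oxolan-3-ol F2.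
- In F2 the propargylic C–O bond favours 5-exo closure under Ag2CO3 (10 mol %, benzene, rt). This gives (2Z,3R,3aS,5R,6aS)-5-[(1S)-1-bromopropyl]-2-[(3Z)-6-(trimethylsilyl)hex-3-en-5-yn-1-ylidene]hexahydrofuro[3,2-b]furan-3-ol F3.
- The endo allylic hydroxyl of F3 is replaced by bromide from the open convex face with CBr4, PPh3 and 2,6-lutidine in CH2Cl2 at −40 °C (SN2, inversion).
- The fallback comes back to the route at 32 and also makes step 19 unnecessary.

**Step 22 (last desilylation).**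
- Risks: base can cause 1,4-loss of HBr (C5–H with C8–Br) or methanolysis of the allylic bromide.
- Fallback: remove the alkyne silyl group before any labile function is present, so that the neutral ring closure becomes the last operation. It sets out from 29.
- K2CO3 in MeOH gives (1S,5Z)-1-[(2S,3S,5R)-5-[(1S)-1-bromopropyl]-3-[(tert-butyldimethylsilyl)oxy]oxolan-2-yl]oct-5-ene-2,7-diyn-1-ol F4.
- CBr4 and PPh3 at −30 °C give tert-butyl({(2R,3S,5R)-2-[(1R,5Z)-1-bromooct-5-ene-2,7-diyn-1-yl]-5-[(1S)-1-bromopropyl]oxolan-3-yl}oxy)dimethylsilane F5.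
- Aqueous HF in MeCN gives (2R,3S,5R)-2-[(1R,5Z)-1-bromooct-5-ene-2,7-diyn-1-yl]-5-[(1S)-1-bromopropyl]oxolan-3-ol F6.
- Ph3PAuNTf2 (5 mol %, CH2Cl2, 0 °C, high dilution) closes ring A, and the fallback comes back to the route at 33.

**Step 10 (bromination of the hindered carbinol next to ring B).**
- Risks: elimination, and participation of the ring oxygen leading to retention or ring expansion.
- Fallback: put in the C13 bromide and ring B together by haloetherification instead of substitution. It sets out from 11.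
- BCl3 with pentamethylbenzene (CH2Cl2, −78 °C) removes the benzyl group without touching the alkene and gives (2R,3S,5E)-3-[(tert-butyldimethylsilyl)oxy]-2-hydroxy-N-methoxy-N-methyloct-5-enamide F1.
- N-Bromosuccinimide in MeCN at −20 °C then brings about 5-exo bromoetherification. Anti addition of O9 and Br across the E-alkene gives the erythro 12R,13S pair, with the 2,5-trans oxolane as the main isomer.
- The cis isomer and any six-membered ether are removed by chromatography.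
- The fallback comes back to the route at 17 and replaces steps 6–10.

## Further compounds
F1 | step 10 | (2R,3S,5E)-3-[(tert-butyldimethylsilyl)oxy]-2-hydroxy-N-methoxy-N-methyloct-5-enamide | CC/C=C/C[C@H](O[Si](C)(C)C(C)(C)C)[C@@H](O)C(=O)N(C)OC
F2 | step 21 | (2R,3S,5R)-5-[(1S)-1-bromopropyl]-2-[(1S,5Z)-1-hydroxy-8-(trimethylsilyl)oct-5-ene-2,7-diyn-1-yl]oxolan-3-ol | CC[C@H](Br)[C@H]1C[C@H](O)[C@@H](O1)[C@@H](O)C#CC/C=C\C#C[Si](C)(C)C
F3 | step 21 | (2Z,3R,3aS,5R,6aS)-5-[(1S)-1-bromopropyl]-2-[(3Z)-6-(trimethylsilyl)hex-3-en-5-yn-1-ylidene]hexahydrofuro[3,2-b]furan-3-ol | C[Si](C)(C)C#C/C=C\C/C=C1\O[C@H]2C[C@H]([C@@H](Br)CC)O[C@H]2[C@H]1O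
F4 | step 22 | (1S,5Z)-1-[(2S,3S,5R)-5-[(1S)-1-bromopropyl]-3-[(tert-butyldimethylsilyl)oxy]oxolan-2-yl]oct-5-ene-2,7-diyn-1-ol | CC[C@H](Br)[C@H]1C[C@H](O[Si](C)(C)C(C)(C)C)[C@@H](O1)[C@@H](O)C#CC/C=C\C#C
F5 | step 22 | tert-butyl({(2R,3S,5R)-2-[(1R,5Z)-1-bromooct-5-ene-2,7-diyn-1-yl]-5-[(1S)-1-bromopropyl]oxolan-3-yl}oxy)dimethylsilane | CC[C@H](Br)[C@H]1C[C@H](O[Si](C)(C)C(C)(C)C)[C@@H](O1)[C@H](Br)C#CC/C=C\C#C
F6 | step 22 | (2R,3S,5R)-2-[(1R,5Z)-1-bromooct-5-ene-2,7-diyn-1-yl]-5-[(1S)-1-bromopropyl]oxolan-3-ol | CC[C@H](Br)[C@H]1C[C@H](O)[C@@H](O1)[C@H](Br)C#CC/C=C\C#C
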